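## Analysis of the target

Target 13 is a phenylcoumaran neolignan built on a 2,3-dihydrobenzofuran (O1, C2, C3, C3a to C7a). Ring A carries a methoxy group at C7 and an (E)-propenoic acid at C5. C2 bears a 4-hydroxy-3,5-dimethoxyphenyl (syringyl) ring and C3 a hydroxymethyl group. The two adjacent stereocentres are 2S,3R, which puts the aryl group and the CH2OH arm trans on the five-membered ring, the more stable arrangement. The C2–O1 bond is benzylic and para to a free phenol, so it can ionize under acid and open through a para-quinone methide under hot base. The phenol is easily oxidized, and the cinnamic acid is a Michael acceptor that must be absent during organometallic steps. The difficulty is therefore the absolute configuration at two contiguous benzylic centres, one of which is labile. The strategy rests on C3: it carries an exocyclic one-carbon group and is bonded directly to ring A at C3a. That C3a–C3(–C) array is what the carbonyl carbon and α-carbon of a 2-arylchroman-4-one become when the ring A carbon shifts from the carbonyl carbon to the α-carbon.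

## Retrosynthetic reasoning

**13 to 12.** No skeletal bond is cut. The acid is masked as a methyl ester and the phenol as a tosylate, and both fall to hydroxide in one final operation. The phenol stays masked until the end because a free syringyl phenol would be oxidized by the iodine reagent, would make its ring a migrating group, and would labilize C2–O1.

**12 to 11.** The bond between C5 of ring A and the alkene is cut, leaving a C5 bromide. The acrylate is introduced late because it would outcompete chromone 4 as an acceptor in the conjugate addition and would be exposed to the oxidant. The bromine is inert to rhodium, trivalent iodine and borohydride, and it blocks the position para to O1. The forward reaction must be an E-selective Mizoroki–Heck coupling at C–Br that leaves the aryl sulfonate alone.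

**11 to 10.** The CH2OH group is traced to a methyl ester on C3. Reduction directly after the key step removes the acidic C3–H before any basic step, so the trans relation is locked.

**10 to 7.** This is the central disconnection. The C3–C3a bond is cut and C3a is reattached to the ester carbon, which becomes the C4 carbonyl of a six-membered pyranone. A two-stereocentre problem becomes a one-stereocentre problem, because C3 is now derived from C2. The forward reaction is an oxidative 1,2-shift of the ring A carbon with a trivalent iodine oxidant.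

**7 to 4 and 6.** The C2–aryl bond is cut. Asymmetric conjugate addition of arylboronate 6 to chromone 4 forms this bond and sets C2 under catalyst control. It is preferred to a chalcone cyclization, which has no reliable enantioselective variant for this substitution pattern.

**6 to 5; 4 to 2 to 1.** Boronate 6 comes from phenol 5 by sulfonylation. Chromone 4 comes from acetophenone 2 by one-carbon homologation through enaminone 3, and 2 from 1 by bromination para to the phenol.

## Alternatives that were turned down

**Alternative 1:** The C2–aryl bond and the C3–C3a bond are cut together, giving alkenyl boronate A2, aryllithium A4 and ring A triflate A3.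
- Forward step: A4 adds to boron of A2. A palladium catalyst with a chiral ferrocenyl diphosphine then delivers the aryl group of A3 to the alkene of the ate complex. The syringyl group shifts from boron to the adjacent carbon and ring A ends on the next one, giving boronate A1 with both benzylic stereocentres.
- For it: three simple pieces, two C–C bonds and two stereocentres in one catalytic event, and the CH2O arm at the right oxidation level. On convergence it is stronger than the chosen route.
- Against it: the alkene of A2 is 1,2-disubstituted, where the metallate shift is slower and direct Suzuki–Miyaura transfer competes. A3 is hindered by an ortho alkoxy group. A1 is still acyclic, and O1–C2 must then be made at a carbon benzylic to a para-oxygenated ring. Displacement there tends to run through a cation or quinone methide, so the configuration at the boron-bearing carbon is not transferred reliably. Four protecting groups and a separate aldehyde homologation add steps.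
- Comparison: the chosen route has O1–C2 in place from the chromone stage and never makes or breaks it after C2 is set, and C3 follows from C2 by a stereospecific shift.

**Alternative 2:** The C3–C3a bond and the C–O bond of the hydroxymethyl arm are cut, leading to aryl iodide A6, an ether of a 2-iodophenol with an enantiopure 1-arylallyl alcohol.
- Forward step: a ring A aryl radical generated from the C–I bond by tin-mediated photolysis adds 5-exo to the internal alkene carbon. The primary radical is captured by a nitroxide to give A5.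
- For it: such closures are fast, the oxygen of the arm arrives in the same step, and the C5 aldehyde is ready for condensation to the acrylic acid. Its end-game could be shorter than the one chosen here.
- Against it: A6 is a secondary ether that is both allylic and benzylic to an electron-rich ring. Its enantioselective construction risks ionization and allylic transposition, and its C–H is placed for 1,5-hydrogen transfer to the aryl radical. C2 steers C3 only through a modest preference in an early chair-like transition state, and a cis product cannot be corrected because C3 has no acidifying group. Stoichiometric tin and a later N–O reduction are further costs.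
- Comparison: the chosen route derives C3 from C2 by an invertive shift and keeps an enolizable ester as a safeguard.

**Alternative 3:** Ring A is disconnected at C3a–C4 and C7–C7a. Ketene acetal A8 of a trans-4,5-disubstituted butyrolactone supplies C7a and C3a, and pyrone A9 supplies C4 to C7 with the methoxy and ester groups.
- Forward step: [4+2] cycloaddition, decarboxylative cycloreversion and loss of the silyloxy group give arene A7.
- For it: both stereocentres are fixed in a saturated lactone before the arene exists, partner polarity dictates the regiochemistry, and no oxidant meets the electron-rich rings. On stereochemical safety after ring formation it is at least as good as the chosen plan.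
- Against it: the stereochemical problem is only moved to the lactone, which needs its own asymmetric synthesis. The cycloaddition must join a fully substituted ketene acetal carbon to the methoxy-bearing pyrone carbon, and the methoxy group makes the pyrone less electron-poor. A7 has C5 at the benzoate level, so reduction, reoxidation, olefination and two desilylations remain.
- Comparison: the chosen route is shorter, uses one catalytic asymmetric step, and converts the C5 bromine to the acrylate in one coupling.

Key step: step 5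

Remark on the chemistry: the sense of induction of the diene ligand in step 4 is assigned by analogy with additions to cyclic enones; if the opposite face is attacked, the mirror-image ligand is used.

## Route

Step 1
Reactants: 1 1-(2-hydroxy-3-methoxyphenyl)ethanone
Product: 2 1-(5-bromo-2-hydroxy-3-methoxyphenyl)ethanone
Conditions: NBS (1.05 equiv), MeCN, 0 °C to rt
Reagents that add atoms: N-bromosuccinimide, O=C1CCC(=O)N1Br
Why: Electrophilic aromatic bromination; the phenol directs para because both ortho positions are occupied, and the ring is too activated for side-chain bromination to compete.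

Step 2
Reactants: 2 1-(5-bromo-2-hydroxy-3-methoxyphenyl)ethanone
Product: 4 6-bromo-8-methoxy-4H-chromen-4-one, via enaminone 3 (not isolated)
Conditions: Me2NCH(OMe)2, toluene, 100 °C; concentrate; then conc. HCl, CH2Cl2, 40 °C
Reagents that add atoms: N,N-dimethylformamide dimethyl acetal, COC(OC)N(C)C
Why: Condensation of the methyl ketone with the amide acetal gives the enaminone, and acid then promotes intramolecular addition of the phenol and elimination of dimethylamine (enaminone route to chromones).

Step 3
Reactants: 5 2,6-dimethoxy-4-(4,4,5,5-tetramethyl-1,3,2-dioxaborolan-2-yl)phenol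
Product: 6 2,6-dimethoxy-4-(4,4,5,5-tetramethyl-1,3,2-dioxaborolan-2-yl)phenyl 4-methylbenzenesulfonate
Conditions: TsCl, Et3N, DMAP (cat.), CH2Cl2, 0 °C to rt
Reagents that add atoms: p-toluenesulfonyl chloride, Cc1ccc(cc1)S(=O)(=O)Cl
Why: O-Sulfonylation of a phenol with nucleophilic catalysis; the pinacol boronate is inert to these anhydrous, weakly basic conditions.

Step 4
Reactants: 4 6-bromo-8-methoxy-4H-chromen-4-one; 6 2,6-dimethoxy-4-(4,4,5,5-tetramethyl-1,3,2-dioxaborolan-2-yl)phenyl 4-methylbenzenesulfonate
Product: 7 4-[(2S)-6-bromo-8-methoxy-4-oxo-3,4-dihydro-2H-chromen-2-yl]-2,6-dimethoxyphenyl 4-methylbenzenesulfonate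
Conditions: [Rh(C2H4)2Cl]2 (2.5 mol %), (1S,4S)-2,5-diphenylbicyclo[2.2.2]octa-2,5-diene (5.5 mol %), aq KOH (0.5 equiv), 1,4-dioxane/H2O 10:1, 50 °C
Reagents that add atoms: none
Why: Rhodium-catalyzed asymmetric 1,4-addition of an arylboron reagent to a chromone (Hayashi–Miyaura reaction); hydroxide activates the pinacol ester for transmetalation to monovalent rhodium. The chiral diene selects the enantiotopic face of C2 on insertion and water protonates the rhodium enolate, setting C2 as S. The aryl bromide and aryl tosylate do not react with rhodium under these conditions.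

Step 5
Reactants: 7 4-[(2S)-6-bromo-8-methoxy-4-oxo-3,4-dihydro-2H-chromen-2-yl]-2,6-dimethoxyphenyl 4-methylbenzenesulfonate
Product: 10 methyl (2S,3S)-5-bromo-7-methoxy-2-[3,5-dimethoxy-4-(tosyloxy)phenyl]-2,3-dihydro-1-benzofuran-3-carboxylate, via methyl enol ether 8 (not isolated), via iodanyl ketal 9 (not isolated)
Conditions: PhI(OAc)2 (1.3 equiv), conc. H2SO4, HC(OMe)3, rt
Reagents that add atoms: trimethyl orthoformate, COC(OC)OC (methoxy group of the ester); water, O (carbonyl oxygen, on hydrolysis of the dimethoxycarbenium ion at work-up)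
Why: Acid and trimethyl orthoformate convert the C4 ketone of 7 into its dimethyl ketal and the methyl enol ether 8; the trivalent iodine reagent attacks C3 of 8 on the face remote from the C2 aryl group and methanol re-adds at C4, giving the trans iodanyl ketal 9 with the C2 aryl group and the C3–I bond both pseudo-equatorial. In that arrangement the C3–I bond is antiperiplanar to the ring bond C4–C4a, so departure of iodobenzene is assisted by a 1,2-shift of the ring A carbon C4a from C4 to C3 through a bridged arenium ion, which forms the C3–C3a bond with inversion at C3 and leaves C4 as a dimethoxycarbenium ion that becomes the methyl ester on work-up. The closest known reaction type is the oxidative ring contraction of flavanones to methyl trans-2-aryl-2,3-dihydrobenzofuran-3-carboxylates with PhI(OAc)2 or Tl(NO3)3 in acidified trimethyl orthoformate. The five-membered ring O1–C2–C3–C3a–C7a is not closed by a cyclization; it arises by contraction of the pyranone through this 1,2-aryl shift. The new stereocentre C3 is controlled by C2: anti addition of iodine followed by invertive migration places the ester trans to the aryl group (2S,3S), and because C3–H is enolizable any cis ester can be equilibrated to the same trans isomer. The step needs ring A to migrate in preference to the C2 aryl group, which would lead to an isoflavone, and needs C2 to keep its configuration. The tosylate secures both, since the sulfonylated syringyl ring is a poor bridging group, resists the oxidant and does not stabilize a benzylic cation at C2, while C4a is activated by the ortho ring oxygen. The bromine at C6 blocks the position para to O1 against electrophilic attack.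

Step 6
Reactants: 10 methyl (2S,3S)-5-bromo-7-methoxy-2-[3,5-dimethoxy-4-(tosyloxy)phenyl]-2,3-dihydro-1-benzofuran-3-carboxylate
Product: 11 4-[(2S,3R)-5-bromo-3-(hydroxymethyl)-7-methoxy-2,3-dihydro-1-benzofuran-2-yl]-2,6-dimethoxyphenyl 4-methylbenzenesulfonate
Conditions: LiBH4, THF, 0 °C to rt
Reagents that add atoms: none
Why: Chemoselective hydride reduction of the methyl ester; the aryl bromide and aryl sulfonate are inert to LiBH4. No bond at C3 is broken; the descriptor changes from S to R only because CH2OH ranks below C2.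

Step 7
Reactants: 11 4-[(2S,3R)-5-bromo-3-(hydroxymethyl)-7-methoxy-2,3-dihydro-1-benzofuran-2-yl]-2,6-dimethoxyphenyl 4-methylbenzenesulfonate
Product: 12 methyl (E)-3-[(2S,3R)-3-(hydroxymethyl)-7-methoxy-2-[3,5-dimethoxy-4-(tosyloxy)phenyl]-2,3-dihydro-1-benzofuran-5-yl]prop-2-enoate
Conditions: methyl acrylate, Pd(OAc)2 (5 mol %), P(o-tol)3 (15 mol %), Et3N, DMF, 100 °C
Reagents that add atoms: methyl acrylate, C=CC(=O)OC
Why: Mizoroki–Heck reaction; zerovalent palladium inserts into the C–Br bond but not into the aryl tosylate with this ligand. Syn insertion and syn β-hydride elimination give the E-alkene.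

Step 8
Reactants: 12 methyl (E)-3-[(2S,3R)-3-(hydroxymethyl)-7-methoxy-2-[3,5-dimethoxy-4-(tosyloxy)phenyl]-2,3-dihydro-1-benzofuran-5-yl]prop-2-enoate
Product: 13 (E)-3-[(2S,3R)-2-(4-hydroxy-3,5-dimethoxyphenyl)-3-(hydroxymethyl)-7-methoxy-2,3-dihydro-1-benzofuran-5-yl]prop-2-enoic acid
Conditions: KOH, MeOH/THF/H2O, 60 °C, under Ar; then 1 M HCl to pH 3
Reagents that add atoms: potassium hydroxide, [K+].[OH-]
Why: Saponification of the methyl ester and hydrolysis of the aryl sulfonate by attack of hydroxide at sulfur. Neither stereocentre carries an acidifying group at this stage, and oxygen is excluded to protect the phenoxide.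

## Compound list

1 | 1-(2-hydroxy-3-methoxyphenyl)ethanone | CC(=O)c1cccc(OC)c1O | starting material
2 | 1-(5-bromo-2-hydroxy-3-methoxyphenyl)ethanone | CC(=O)c1cc(Br)cc(OC)c1O | intermediate
3 | (E)-1-(5-bromo-2-hydroxy-3-methoxyphenyl)-3-(dimethylamino)prop-2-en-1-one | CN(C)/C=C/C(=O)c1cc(Br)cc(OC)c1O | intermediate
4 | 6-bromo-8-methoxy-4H-chromen-4-one | COc1cc(Br)cc2c1occc2=O | intermediate
5 | 2,6-dimethoxy-4-(4,4,5,5-tetramethyl-1,3,2-dioxaborolan-2-yl)phenol | COc1cc(B2OC(C)(C)C(C)(C)O2)cc(OC)c1O | starting material
6 | 2,6-dimethoxy-4-(4,4,5,5-tetramethyl-1,3,2-dioxaborolan-2-yl)phenyl 4-methylbenzenesulfonate | COc1cc(B2OC(C)(C)C(C)(C)O2)cc(OC)c1OS(=O)(=O)c3ccc(C)cc3 | intermediate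
7 | 4-[(2S)-6-bromo-8-methoxy-4-oxo-3,4-dihydro-2H-chromen-2-yl]-2,6-dimethoxyphenyl 4-methylbenzenesulfonate | COc1cc([C@H]2Oc3c(OC)cc(Br)cc3C(=O)C2)cc(OC)c1OS(=O)(=O)c4ccc(C)cc4 | intermediate
8 | 4-[(2S)-6-bromo-4,8-dimethoxy-2H-chromen-2-yl]-2,6-dimethoxyphenyl 4-methylbenzenesulfonate | COc1cc([C@H]2Oc3c(OC)cc(Br)cc3C(OC)=C2)cc(OC)c1OS(=O)(=O)c4ccc(C)cc4 | intermediate
9 | 4-[(2R,3R)-3-[acetoxy(phenyl)-λ3-iodanyl]-6-bromo-4,4,8-trimethoxy-3,4-dihydro-2H-chromen-2-yl]-2,6-dimethoxyphenyl 4-methylbenzenesulfonate (aryl and iodine trans; C2 untouched, descriptor changed by priority) | COc1cc([C@H]2Oc3c(OC)cc(Br)cc3C(OC)(OC)[C@@H]2[I](OC(C)=O)c5ccccc5)cc(OC)c1OS(=O)(=O)c4ccc(C)cc4 | intermediate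
10 | methyl (2S,3S)-5-bromo-7-methoxy-2-[3,5-dimethoxy-4-(tosyloxy)phenyl]-2,3-dihydro-1-benzofuran-3-carboxylate (trans) | COc1cc([C@H]2Oc3c(OC)cc(Br)cc3[C@@H]2C(=O)OC)cc(OC)c1OS(=O)(=O)c4ccc(C)cc4 | intermediate
11 | 4-[(2S,3R)-5-bromo-3-(hydroxymethyl)-7-methoxy-2,3-dihydro-1-benzofuran-2-yl]-2,6-dimethoxyphenyl 4-methylbenzenesulfonate | COc1cc([C@H]2Oc3c(OC)cc(Br)cc3[C@@H]2CO)cc(OC)c1OS(=O)(=O)c4ccc(C)cc4 | intermediate
12 | methyl (E)-3-[(2S,3R)-3-(hydroxymethyl)-7-methoxy-2-[3,5-dimethoxy-4-(tosyloxy)phenyl]-2,3-dihydro-1-benzofuran-5-yl]prop-2-enoate | COc1cc([C@H]2Oc3c(OC)cc(/C=C/C(=O)OC)cc3[C@@H]2CO)cc(OC)c1OS(=O)(=O)c4ccc(C)cc4 | intermediate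
13 | (E)-3-[(2S,3R)-2-(4-hydroxy-3,5-dimethoxyphenyl)-3-(hydroxymethyl)-7-methoxy-2,3-dihydro-1-benzofuran-5-yl]prop-2-enoic acid | COc1cc([C@H]2Oc3c(OC)cc(/C=C/C(=O)O)cc3[C@@H]2CO)cc(OC)c1O | target

## Step count and least certain steps

Total step count: 8. Longest linear sequence: 7 (steps 1, 2, 4, 5, 6, 7, 8); step 3 is the side branch.

**Step 5 (key step).**
- Risk: the C2 aryl group may shift to C3 instead of the ring A carbon, or simple dehydrogenation across C2–C3 may win. Strong acid could open the C2–O1 bond and erode C2, and excess oxidant could dehydrogenate the product ester.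
- Fallback, from 7 back to 10, is a Wolff ring contraction, which moves the same ring A carbon by a different mechanism. Compound 7 is deprotonated with LiN(SiMe3)2 in THF at −78 °C and acylated with 2,2,2-trifluoroethyl trifluoroacetate to give 4-[(2S)-6-bromo-8-methoxy-4-oxo-3-(trifluoroacetyl)-3,4-dihydro-2H-chromen-2-yl]-2,6-dimethoxyphenyl 4-methylbenzenesulfonate F1. Diazo transfer with MsN3, Et3N and water in MeCN gives 4-[(2R)-6-bromo-3-diazo-8-methoxy-4-oxo-3,4-dihydro-2H-chromen-2-yl]-2,6-dimethoxyphenyl 4-methylbenzenesulfonate F2. Irradiation of F2 in MeOH expels nitrogen, the ring A carbon migrates to the carbene carbon, and methanol traps the ketene as ester 10 together with its cis epimer, methyl (2S,3R)-5-bromo-7-methoxy-2-[3,5-dimethoxy-4-(tosyloxy)phenyl]-2,3-dihydro-1-benzofuran-3-carboxylate F3. Catalytic NaOMe in MeOH at 0 °C converges F3 on 10.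

**Step 4.**
- Risk: slow transmetalation of the pinacol ester with competing protodeboronation, hydroxide-induced ring opening of the flavanone to the hydroxychalcone (which would racemize C2), or delivery of the aryl group to the wrong face.
- Fallback, from 2 back to 7, builds the flavanone by aldol condensation and oxa-Michael closure and resolves it. Commercial 4-hydroxy-3,5-dimethoxybenzaldehyde F4 is tosylated (TsCl, Et3N, CH2Cl2) to 4-formyl-2,6-dimethoxyphenyl 4-methylbenzenesulfonate F5. Acid-mediated Claisen–Schmidt condensation of 2 with F5 (SOCl2, EtOH, rt) gives (E)-1-(5-bromo-2-hydroxy-3-methoxyphenyl)-3-[3,5-dimethoxy-4-(tosyloxy)phenyl]prop-2-en-1-one F6. NaOAc in refluxing EtOH closes F6 to racemic 4-(6-bromo-8-methoxy-4-oxo-3,4-dihydro-2H-chromen-2-yl)-2,6-dimethoxyphenyl 4-methylbenzenesulfonate F7. Preparative chromatography on a chiral stationary phase gives 7.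

**Step 7.**
- Risk: sluggish oxidative addition into the electron-rich bromide at the temperature needed, with catalyst decomposition and hydrodebromination.
- Fallback, from 11 back to 13, replaces carbopalladation by transmetalation. Suzuki–Miyaura coupling of 11 with commercial ethyl (E)-3-(4,4,5,5-tetramethyl-1,3,2-dioxaborolan-2-yl)prop-2-enoate F8 (Pd(dppf)Cl2, K3PO4, dioxane/H2O, 80 °C) gives ethyl (E)-3-[(2S,3R)-3-(hydroxymethyl)-7-methoxy-2-[3,5-dimethoxy-4-(tosyloxy)phenyl]-2,3-dihydro-1-benzofuran-5-yl]prop-2-enoate F9. F9 is hydrolyzed under the conditions of step 8 to 13.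

**Step 8.**
- Risk: the sulfonate may cleave too slowly at a temperature the product tolerates. The phenoxide could open the C2–O1 bond through a para-quinone methide, which would epimerize C2 or fragment the side arm, and it could be oxidized by air.
- Fallback, from 5 and 4 back to 13, uses a pivalate in place of the tosylate so that phenoxide is only formed at room temperature. Phenol 5 is acylated (t-BuCOCl, Et3N, DMAP, CH2Cl2) to 2,6-dimethoxy-4-(4,4,5,5-tetramethyl-1,3,2-dioxaborolan-2-yl)phenyl 2,2-dimethylpropanoate F10. Addition to 4 as in step 4 gives 4-[(2S)-6-bromo-8-methoxy-4-oxo-3,4-dihydro-2H-chromen-2-yl]-2,6-dimethoxyphenyl 2,2-dimethylpropanoate F11. Ring contraction as in step 5 gives methyl (2S,3S)-5-bromo-2-[3,5-dimethoxy-4-(pivaloyloxy)phenyl]-7-methoxy-2,3-dihydro-1-benzofuran-3-carboxylate F12. Excess i-Bu2AlH in CH2Cl2 at −78 °C reduces the methyl ester and removes the pivalate, giving 4-[(2S,3R)-5-bromo-3-(hydroxymethyl)-7-methoxy-2,3-dihydro-1-benzofuran-2-yl]-2,6-dimethoxyphenol F13. The Heck coupling of step 7, in which Et3N in DMF does not ionize the phenol appreciably, gives methyl (E)-3-[(2S,3R)-2-(4-hydroxy-3,5-dimethoxyphenyl)-3-(hydroxymethyl)-7-methoxy-2,3-dihydro-1-benzofuran-5-yl]prop-2-enoate F14. LiOH in THF/H2O at 20 °C gives 13.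

## Further compounds

F1 | step 5 | 4-[(2S)-6-bromo-8-methoxy-4-oxo-3-(trifluoroacetyl)-3,4-dihydro-2H-chromen-2-yl]-2,6-dimethoxyphenyl 4-methylbenzenesulfonate | COc1cc([C@H]2Oc3c(OC)cc(Br)cc3C(=O)C2C(=O)C(F)(F)F)cc(OC)c1OS(=O)(=O)c4ccc(C)cc4
F2 | step 5 | 4-[(2R)-6-bromo-3-diazo-8-methoxy-4-oxo-3,4-dihydro-2H-chromen-2-yl]-2,6-dimethoxyphenyl 4-methylbenzenesulfonate | COc1cc([C@H]2Oc3c(OC)cc(Br)cc3C(=O)C2=[N+]=[N-])cc(OC)c1OS(=O)(=O)c4ccc(C)cc4
F3 | step 5 | methyl (2S,3R)-5-bromo-7-methoxy-2-[3,5-dimethoxy-4-(tosyloxy)phenyl]-2,3-dihydro-1-benzofuran-3-carboxylate (cis) | COc1cc([C@H]2Oc3c(OC)cc(Br)cc3[C@H]2C(=O)OC)cc(OC)c1OS(=O)(=O)c4ccc(C)cc4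
F4 | step 4 | 4-hydroxy-3,5-dimethoxybenzaldehyde (purchased) | COc1cc(C=O)cc(OC)c1O
F5 | step 4 | 4-formyl-2,6-dimethoxyphenyl 4-methylbenzenesulfonate | COc1cc(C=O)cc(OC)c1OS(=O)(=O)c2ccc(C)cc2
F6 | step 4 | (E)-1-(5-bromo-2-hydroxy-3-methoxyphenyl)-3-[3,5-dimethoxy-4-(tosyloxy)phenyl]prop-2-en-1-one | COc1cc(/C=C/C(=O)c2cc(Br)cc(OC)c2O)cc(OC)c1OS(=O)(=O)c3ccc(C)cc3
F7 | step 4 | racemic 4-(6-bromo-8-methoxy-4-oxo-3,4-dihydro-2H-chromen-2-yl)-2,6-dimethoxyphenyl 4-methylbenzenesulfonate | COc1cc(C2Oc3c(OC)cc(Br)cc3C(=O)C2)cc(OC)c1OS(=O)(=O)c4ccc(C)cc4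
F8 | step 7 | ethyl (E)-3-(4,4,5,5-tetramethyl-1,3,2-dioxaborolan-2-yl)prop-2-enoate (purchased) | CCOC(=O)/C=C/B1OC(C)(C)C(C)(C)O1
F9 | step 7 | ethyl (E)-3-[(2S,3R)-3-(hydroxymethyl)-7-methoxy-2-[3,5-dimethoxy-4-(tosyloxy)phenyl]-2,3-dihydro-1-benzofuran-5-yl]prop-2-enoate | COc1cc([C@H]2Oc3c(OC)cc(/C=C/C(=O)OCC)cc3[C@@H]2CO)cc(OC)c1OS(=O)(=O)c4ccc(C)cc4
F10 | step 8 | 2,6-dimethoxy-4-(4,4,5,5-tetramethyl-1,3,2-dioxaborolan-2-yl)phenyl 2,2-dimethylpropanoate | COc1cc(B2OC(C)(C)C(C)(C)O2)cc(OC)c1OC(=O)C(C)(C)C
F11 | step 8 | 4-[(2S)-6-bromo-8-methoxy-4-oxo-3,4-dihydro-2H-chromen-2-yl]-2,6-dimethoxyphenyl 2,2-dimethylpropanoate | COc1cc([C@H]2Oc3c(OC)cc(Br)cc3C(=O)C2)cc(OC)c1OC(=O)C(C)(C)C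
F12 | step 8 | methyl (2S,3S)-5-bromo-2-[3,5-dimethoxy-4-(pivaloyloxy)phenyl]-7-methoxy-2,3-dihydro-1-benzofuran-3-carboxylate | COc1cc([C@H]2Oc3c(OC)cc(Br)cc3[C@@H]2C(=O)OC)cc(OC)c1OC(=O)C(C)(C)C
F13 | step 8 | 4-[(2S,3R)-5-bromo-3-(hydroxymethyl)-7-methoxy-2,3-dihydro-1-benzofuran-2-yl]-2,6-dimethoxyphenol | COc1cc([C@H]2Oc3c(OC)cc(Br)cc3[C@@H]2CO)cc(OC)c1O
F14 | step 8 | methyl (E)-3-[(2S,3R)-2-(4-hydroxy-3,5-dimethoxyphenyl)-3-(hydroxymethyl)-7-methoxy-2,3-dihydro-1-benzofuran-5-yl]prop-2-enoate | COc1cc([C@H]2Oc3c(OC)cc(/C=C/C(=O)OC)cc3[C@@H]2CO)cc(OC)c1O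
A1 | alternative 1 | 2-[(1S,2R)-3-[tert-butyl(dimethyl)silyl]oxy-1-(3,5-dimethoxy-4-triisopropylsilyloxyphenyl)-2-[5-(1,3-dioxolan-2-yl)-3-methoxy-2-(methoxymethoxy)phenyl]propyl]-4,4,5,5-tetramethyl-1,3,2-dioxaborolane (syn) | COc1cc([C@@H](B4OC(C)(C)C(C)(C)O4)[C@@H](CO[Si](C)(C)C(C)(C)C)c2cc(C3OCCO3)cc(OC)c2OCOC)cc(OC)c1O[Si](C(C)C)(C(C)C)C(C)C
A2 | alternative 1 | tert-butyl(dimethyl){[(E)-3-(4,4,5,5-tetramethyl-1,3,2-dioxaborolan-2-yl)prop-2-en-1-yl]oxy}silane | CC(C)(C)[Si](C)(C)OC/C=C/B1OC(C)(C)C(C)(C)O1
A3 | alternative 1 | 5-(1,3-dioxolan-2-yl)-3-methoxy-2-(methoxymethoxy)phenyl trifluoromethanesulfonate | COCOc1c(OC)cc(C2OCCO2)cc1OS(=O)(=O)C(F)(F)F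
A4 | alternative 1 | [3,5-dimethoxy-4-(triisopropylsilyloxy)phenyl]lithium | [Li]c1cc(OC)c(O[Si](C(C)C)(C(C)C)C(C)C)c(OC)c1
A5 | alternative 2 | (2S,3R)-2-(3,5-dimethoxy-4-triisopropylsilyloxyphenyl)-7-methoxy-3-[(2,2,6,6-tetramethylpiperidin-1-yl)oxymethyl]-2,3-dihydro-1-benzofuran-5-carbaldehyde | COc1cc([C@H]2Oc3c(OC)cc(C=O)cc3[C@@H]2CON4C(C)(C)CCCC4(C)C)cc(OC)c1O[Si](C(C)C)(C(C)C)C(C)C
A6 | alternative 2 | 3-iodo-5-methoxy-4-{[(1S)-1-(3,5-dimethoxy-4-triisopropylsilyloxyphenyl)prop-2-en-1-yl]oxy}benzaldehyde | O=Cc1cc(I)c(O[C@@H](C=C)c2cc(OC)c(O[Si](C(C)C)(C(C)C)C(C)C)c(OC)c2)c(OC)c1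
A7 | alternative 3 | methyl (2S,3R)-2-{4-[tert-butyl(dimethyl)silyl]oxy-3,5-dimethoxyphenyl}-3-{[tert-butyl(dimethyl)silyl]oxymethyl}-7-methoxy-2,3-dihydro-1-benzofuran-5-carboxylate | COc1cc([C@H]2Oc3c(OC)cc(C(=O)OC)cc3[C@@H]2CO[Si](C)(C)C(C)(C)C)cc(OC)c1O[Si](C)(C)C(C)(C)C
A8 | alternative 3 | tert-butyl{[(4R,5S)-5-{4-[tert-butyl(dimethyl)silyl]oxy-3,5-dimethoxyphenyl}-4-{[tert-butyl(dimethyl)silyl]oxymethyl}-4,5-dihydrofuran-2-yl]oxy}dimethylsilane | COc1cc([C@H]2OC(O[Si](C)(C)C(C)(C)C)=C[C@@H]2CO[Si](C)(C)C(C)(C)C)cc(OC)c1O[Si](C)(C)C(C)(C)C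
A9 | alternative 3 | methyl 3-methoxy-2-oxo-2H-pyran-5-carboxylate | COC(=O)c1coc(=O)c(OC)c1
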